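Both cyclohexane rings of the target are the same 5-O-caffeoyl ent-quinate (mirror image of the natural series), so one ring synthesis serves twice. In each ring C1(OH)(CO2R)–C2H2–C3(O) is a β-hydroxy ketone pattern once C3 is drawn as a ketone, and the ring is cut at C1–C2. The key step is the corresponding intramolecular aldol addition: an enolate formed at the terminal methyl group of a 2,6-dioxoheptanoate (this carbon becomes C2) attacks the keto group next to the ester (it becomes C1), closing the carbocycle and fixing C1 in one operation. The precursor holds the trans C4/C5 oxygens, taken from L-tartrate, in a dioxolane. One late intermediate then serves as both partners of the tertiary inter-ring ester.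

Key step: step 6

Remark (numbering and series): ring carbons are numbered as in quinic acid (C1 carries OH and the carboxyl; O3 and O4 are cis to each other and to O1; O5 is trans to O4 and cis to the carboxyl). Read from the target SMILES, both rings are the enantiomer of natural (−)-quinate, i.e. the (1R,3S,4R,5S)-tetrol acid ("ent-quinate"), and both caffeoyl groups sit on O5. Ring A is the acyl ring (free O1–H in the target), ring B the ring with the free carboxyl.
Remark (precursor design): the 4,5-diol is carried as a trans-dioxolane, not as two separate ethers. The acetal keeps the ketone α-centre in its thermodynamic trans arrangement, pre-folds the chain, makes the ring methine a poor site for β-elimination, and later migrates to O3/O4 in one step. The ring closure is 6-(enolendo)-exo-trig, because both enolate carbons become ring members.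
Remark (availability): compound 1, the acetonide of dimethyl L-tartrate, is taken as a catalogue compound.

Step 1
Reactants: 1 dimethyl (4R,5R)-2,2-dimethyl-1,3-dioxolane-4,5-dicarboxylate (dimethyl 2,3-O-isopropylidene-L-tartrate)
Product: 2 methyl (4R,5S)-5-(hydroxymethyl)-2,2-dimethyl-1,3-dioxolane-4-carboxylate
Conditions: NaBH4 (0.5 equiv), MeOH, −10 → 0 °C
Reagents that add atoms: none
Why: Borohydride reduction of an α-alkoxy-activated ester, run with a deficit of hydride so that the C2-symmetric diester is reduced once (a statistical desymmetrisation, unreacted 1 being recycled); neither stereocentre is touched and lactonisation of 2 is prevented by the trans ring fusion it would require.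

Step 2
Reactants: 2 methyl (4R,5S)-5-(hydroxymethyl)-2,2-dimethyl-1,3-dioxolane-4-carboxylate
Product: 3 (4R,5S)-5-(hydroxymethyl)-N-methoxy-N,2,2-trimethyl-1,3-dioxolane-4-carboxamide
Conditions: MeNHOMe·HCl (3 equiv), i-PrMgCl (6 equiv), THF, −20 → 0 °C
Reagents that add atoms: N,O-dimethylhydroxylamine hydrochloride, CNOC.Cl
Why: Ester aminolysis by the chloromagnesium amide of N,O-dimethylhydroxylamine (Weinreb amide formation), the free hydroxyl merely consuming one equivalent of base; the α-centre cannot be lost because the trans-dioxolane is the thermodynamic arrangement.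

Step 3
Reactants: 3 (4R,5S)-5-(hydroxymethyl)-N-methoxy-N,2,2-trimethyl-1,3-dioxolane-4-carboxamide; 4 ethyl 1,3-dithiane-2-carboxylate
Product: 7 ethyl 2-{[(4S,5R)-5-[methoxy(methyl)carbamoyl]-2,2-dimethyl-1,3-dioxolan-4-yl]methyl}-1,3-dithiane-2-carboxylate, via primary triflate 5 (not isolated), via sodium dithiane enolate 6 (not isolated)
Conditions: 3, Tf2O (1.05 equiv), 2,6-lutidine, CH2Cl2, −78 °C, cold aqueous wash; 4 (1.3 equiv), NaN(SiMe3)2, THF, −78 °C; crude 5 added to 6, −78 → 0 °C
Reagents that add atoms: none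
Why: SN2 C-alkylation of a glyoxylate acyl-anion equivalent: the soft ester-stabilised dithiane enolate should displace the primary triflate at low temperature without touching the amide, and participation by the amide oxygen is disfavoured because it would build a trans-fused bicyclo[3.3.0] ring.

Step 4
Reactants: 7 ethyl 2-{[(4S,5R)-5-[methoxy(methyl)carbamoyl]-2,2-dimethyl-1,3-dioxolan-4-yl]methyl}-1,3-dithiane-2-carboxylate
Product: 8 ethyl 2-{[(4S,5R)-5-acetyl-2,2-dimethyl-1,3-dioxolan-4-yl]methyl}-1,3-dithiane-2-carboxylate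
Conditions: MeMgBr (1.3 equiv), THF, −78 → −20 °C; aq. NH4Cl
Reagents that add atoms: methylmagnesium bromide, C[Mg]Br
Why: Weinreb ketone synthesis: the α-alkoxy N-methoxy-N-methylamide takes up one methyl group and rests as the magnesium-chelated tetrahedral adduct until work-up, while the ethyl ester on the fully substituted dithiane carbon is too hindered to compete at low temperature.

Step 5
Reactants: 8 ethyl 2-{[(4S,5R)-5-acetyl-2,2-dimethyl-1,3-dioxolan-4-yl]methyl}-1,3-dithiane-2-carboxylate
Product: 9 ethyl 3-[(4S,5R)-5-acetyl-2,2-dimethyl-1,3-dioxolan-4-yl]-2-oxopropanoate (ethyl (4S,5R)-4,5-(isopropylidenedioxy)-2,6-dioxoheptanoate)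
Conditions: N-bromosuccinimide (4 equiv), NaHCO3, acetone/H2O (9:1), −10 °C, 10 min; aq. Na2S2O3
Reagents that add atoms: water, O
Why: Oxidative hydrolysis of the dithioacetal by N-bromosuccinimide in buffered aqueous acetone releases the α-keto ester under non-basic conditions, so its enolate, and with it β-elimination of the ring oxygen, is avoided and the acetal survives.

Step 6
Reactants: 9 ethyl (4S,5R)-4,5-(isopropylidenedioxy)-2,6-dioxoheptanoate
Product: 12 ethyl (1S,4R,5S)-1-hydroxy-4,5-(isopropylidenedioxy)-3-oxocyclohexane-1-carboxylate (ethyl 4,5-O-isopropylidene-3-dehydro-ent-quinate), via boron enolate 10 (not isolated), via boron aldolate 11 (not isolated)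
Conditions: n-Bu2BOTf (1.1 equiv), i-Pr2NEt (1.3 equiv), CH2Cl2, −78 → −20 °C; MeOH/pH 7 phosphate buffer, 0 °C
Reagents that add atoms: none
Why: Bu2BOTf binds the more Lewis-basic methyl ketone and i-Pr2NEt removes a proton from the unhindered CH3 group, giving the terminal boron enolate 10, which adds through carbon to the strongly electrophilic keto group of the α-keto ester and so forms the C1–C2 bond. The closest known reaction type is the boron-mediated aldol addition of a methyl ketone to an α-keto ester, here intramolecular, and it mirrors the aldol step of dehydroquinate biosynthesis. The cyclohexane ring closes in the 6-(enolendo)-exo-trig mode, since both enolate carbons (C2 and C3) become ring members. The new C1 stereocentre is controlled by the chair-like transition state imposed by the trans-dioxolane (O4 and O5 equatorial) in which boron bridges the enolate oxygen and the incoming carbonyl oxygen, an arrangement possible only when the developing C1–O bond is axial, so that the ester lies equatorial and the C1 hydroxyl ends up cis to O4 and trans to O5. The step needs enolisation at the methyl group only: the CH3 enolate has no β-leaving group, the competing ring methine is anchored trans on the dioxolane and poorly aligned for elimination, and a covalent boron enolate formed with a hindered amine at −78 °C avoids the free α-keto ester enolate that would expel the ring oxygen. Only a slight excess of boron reagent and a cold buffered, non-oxidative work-up guard the product against dehydration and against epimerisation at C4.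

Step 7
Reactants: 12 ethyl 4,5-O-isopropylidene-3-dehydro-ent-quinate
Product: 13 ethyl 4,5-O-isopropylidene-ent-quinate (C3–OH cis to O4 and O1)
Conditions: LiBH(s-Bu)3 (2.2 equiv), THF, −78 °C, on freshly prepared 12; aq. NH4Cl
Reagents that add atoms: none
Why: Steric-approach-controlled ketone reduction by a bulky trialkylborohydride: in the chair locked by the trans-fused dioxolane the hydride should enter C3 from the equatorial side (the axial side is screened by the axial C1 oxygen), giving the axial C3 hydroxyl cis to O4 and O1, while ester and acetal are inert at −78 °C.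

Step 8
Reactants: 13 ethyl 4,5-O-isopropylidene-ent-quinate
Product: 14 ethyl 3,4-O-isopropylidene-ent-quinate (O1–H and O5–H free)
Conditions: TsOH·H2O (5 mol %), acetone, rt
Reagents that add atoms: none
Why: Acid-catalysed acetal migration under thermodynamic control: the strained trans-fused 4,5-dioxolane ionises and is recaptured by the cis 3-hydroxyl to give the unstrained cis-fused 3,4-acetal, which frees O5 without touching a stereocentre.

Step 9
Reactants: 14 ethyl 3,4-O-isopropylidene-ent-quinate
Product: 15 allyl 3,4-O-isopropylidene-ent-quinate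
Conditions: allyl alcohol (solvent), NaH (0.2 equiv), rt → 40 °C
Reagents that add atoms: allyl alcohol, C=CCO
Why: Alkoxide-catalysed transesterification driven by allyl alcohol as solvent exchanges ethyl for a carboxyl protecting group that is removable under neutral conditions; any 1,5-lactone formed through O5 is reopened by allyloxide, and no stereocentre is epimerisable.

Step 10
Reactants: 16 caffeic acid
Product: 18 (E)-3-[3,4-bis(tert-butyldimethylsilyloxy)phenyl]prop-2-enoic acid, via tris-silyl caffeate 17 (not isolated)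
Conditions: t-BuMe2SiCl (3.5 equiv), imidazole (7 equiv), DMF, rt; then AcOH/THF/H2O (3:1:1), rt
Reagents that add atoms: tert-butyldimethylsilyl chloride, CC(C)(C)[Si](C)(C)Cl
Why: Exhaustive silylation followed by selective hydrolysis of the silyl ester, which is far more labile than the aryl silyl ethers, gives the phenol-protected acid with the E alkene unchanged.

Step 11
Reactants: 15 allyl 3,4-O-isopropylidene-ent-quinate; 18 (E)-3-[3,4-bis(tert-butyldimethylsilyloxy)phenyl]prop-2-enoic acid
Product: 19 allyl 5-O-[(E)-3,4-bis(tert-butyldimethylsilyloxy)cinnamoyl]-3,4-O-isopropylidene-ent-quinate (O1–H free)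
Conditions: 18 (1.1 equiv), EDC·HCl (1.3 equiv), DMAP (0.3 equiv), CH2Cl2, 0 °C → rt
Reagents that add atoms: none
Why: Carbodiimide/DMAP (Steglich) esterification should acylate only the secondary 5-hydroxyl, the tertiary ester-flanked 1-hydroxyl being far less reactive, and it proceeds with retention at C5 because no C–O bond of the ring is broken.

Step 12
Reactants: 19 allyl 5-O-[(E)-3,4-bis(tert-butyldimethylsilyloxy)cinnamoyl]-3,4-O-isopropylidene-ent-quinate
Product: 20 allyl 5-O-[(E)-3,4-bis(tert-butyldimethylsilyloxy)cinnamoyl]-3,4-O-isopropylidene-1-O-(triethylsilyl)-ent-quinate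
Conditions: Et3SiOTf (1.5 equiv), 2,6-lutidine, CH2Cl2, 0 °C
Reagents that add atoms: triethylsilyl trifluoromethanesulfonate, CC[Si](CC)(CC)OS(=O)(=O)C(F)(F)F
Why: Silylation with a silyl triflate and a hindered pyridine base, a combination that silylates tertiary alcohols, under which ketal, allyl ester, cinnamate and aryl silyl ethers are stable.

Step 13
Reactants: 20 allyl 5-O-[(E)-3,4-bis(tert-butyldimethylsilyloxy)cinnamoyl]-3,4-O-isopropylidene-1-O-(triethylsilyl)-ent-quinate
Product: 21 5-O-[(E)-3,4-bis(tert-butyldimethylsilyloxy)cinnamoyl]-3,4-O-isopropylidene-1-O-(triethylsilyl)-ent-quinic acid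
Conditions: Pd(PPh3)4 (5 mol %), morpholine (5 equiv), THF, rt; work-up at pH 4
Reagents that add atoms: none
Why: Tsuji–Trost deallylation: zerovalent palladium ionises the allyl ester and morpholine captures the π-allyl fragment, a neutral cleavage that spares the cinnamate ester, the silyl ethers and the acetal.

Step 14
Reactants: 21 5-O-[(E)-3,4-bis(tert-butyldimethylsilyloxy)cinnamoyl]-3,4-O-isopropylidene-1-O-(triethylsilyl)-ent-quinic acid; 19 allyl 5-O-[(E)-3,4-bis(tert-butyldimethylsilyloxy)cinnamoyl]-3,4-O-isopropylidene-ent-quinate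
Product: 24 fully protected dimer (ring B: allyl 5-O-(bis-silyl-caffeoyl)-3,4-O-isopropylidene-ent-quinate whose O1 carries the acyl group of 21), via acid chloride 22 (not isolated), via lithium alkoxide 23 (not isolated)
Conditions: 21 (1.3 equiv), 1-chloro-N,N,2-trimethylprop-1-en-1-amine (1.5 equiv), CH2Cl2, 0 °C → rt; 19, LiN(SiMe3)2 (1.05 equiv), THF, −78 °C; 22 added to 23, −78 → 0 °C
Reagents that add atoms: none
Why: Acylation of a pre-formed tertiary lithium alkoxide by an acid chloride generated under neutral conditions, the classical way to esters hindered on both sides: neither partner has an α-hydrogen (no ketene, no enolisation), an O5→O1 acyl shift in 23 is geometrically impossible (1,3-trans), and both quaternary centres react at oxygen or carbonyl carbon only, so their configuration is retained.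

Step 15
Reactants: 24 fully protected dimer (allyl ester)
Product: 25 protected dimer acid (ring B carboxyl free)
Conditions: Pd(PPh3)4 (5 mol %), morpholine (5 equiv), THF, rt; work-up at pH 4
Reagents that add atoms: none
Why: The same palladium-catalysed allyl transfer to morpholine (Tsuji–Trost deallylation) frees the ring B carboxyl without base, so neither the cinnamate esters nor the inter-ring ester is endangered.

Step 16
Reactants: 25 protected dimer acid
Product: 26 target CNP0107948.2
Conditions: 2 M aq. HCl/THF (1:3), degassed, rt, 24–48 h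
Reagents that add atoms: none
Why: Global acid hydrolysis: dilute aqueous mineral acid cleaves both isopropylidene acetals, the triethylsilyl ether and the four aryl silyl ethers, while the cinnamate esters and the doubly tertiary inter-ring ester are stable, acyl migration is slow at low pH and lactonisation of ring B is excluded because its O5 is acylated.

Compound list
1 | dimethyl (4R,5R)-2,2-dimethyl-1,3-dioxolane-4,5-dicarboxylate | COC(=O)[C@@H]1OC(C)(C)O[C@H]1C(=O)OC | starting material
2 | methyl (4R,5S)-5-(hydroxymethyl)-2,2-dimethyl-1,3-dioxolane-4-carboxylate | COC(=O)[C@@H]1OC(C)(C)O[C@H]1CO | intermediate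
3 | (4R,5S)-5-(hydroxymethyl)-N-methoxy-N,2,2-trimethyl-1,3-dioxolane-4-carboxamide | CON(C)C(=O)[C@@H]1OC(C)(C)O[C@H]1CO | intermediate
4 | ethyl 1,3-dithiane-2-carboxylate | CCOC(=O)C1SCCCS1 | starting material
5 | [(4S,5R)-5-[methoxy(methyl)carbamoyl]-2,2-dimethyl-1,3-dioxolan-4-yl]methyl trifluoromethanesulfonate | CON(C)C(=O)[C@@H]1OC(C)(C)O[C@H]1COS(=O)(=O)C(F)(F)F | intermediate (not isolated)
6 | sodium enolate of ethyl 1,3-dithiane-2-carboxylate | [Na+].CCOC([O-])=C1SCCCS1 | intermediate (not isolated)
7 | ethyl 2-{[(4S,5R)-5-[methoxy(methyl)carbamoyl]-2,2-dimethyl-1,3-dioxolan-4-yl]methyl}-1,3-dithiane-2-carboxylate | CON(C)C(=O)[C@@H]1OC(C)(C)O[C@H]1CC2(C(=O)OCC)SCCCS2 | intermediate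
8 | ethyl 2-{[(4S,5R)-5-acetyl-2,2-dimethyl-1,3-dioxolan-4-yl]methyl}-1,3-dithiane-2-carboxylate | CC(=O)[C@@H]1OC(C)(C)O[C@H]1CC2(C(=O)OCC)SCCCS2 | intermediate
9 | ethyl 3-[(4S,5R)-5-acetyl-2,2-dimethyl-1,3-dioxolan-4-yl]-2-oxopropanoate (ethyl (4S,5R)-4,5-(isopropylidenedioxy)-2,6-dioxoheptanoate) | CC(=O)[C@@H]1OC(C)(C)O[C@H]1CC(=O)C(=O)OCC | intermediate (key-step precursor)
10 | dibutylboron enolate of 9 at the methyl ketone (C6=C7) | C=C(OB(CCCC)CCCC)[C@@H]1OC(C)(C)O[C@H]1CC(=O)C(=O)OCC | intermediate (not isolated)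
11 | O1-dibutylboryl aldolate of 12 | CC1(C)O[C@H]2C[C@@](OB(CCCC)CCCC)(C(=O)OCC)CC(=O)[C@@H]2O1 | intermediate (not isolated)
12 | ethyl (1S,4R,5S)-1-hydroxy-4,5-(isopropylidenedioxy)-3-oxocyclohexane-1-carboxylate (ethyl 4,5-O-isopropylidene-3-dehydro-ent-quinate) | CC1(C)O[C@H]2C[C@@](O)(C(=O)OCC)CC(=O)[C@@H]2O1 | intermediate (key-step product)
13 | ethyl 4,5-O-isopropylidene-ent-quinate | CC1(C)O[C@H]2C[C@@](O)(C(=O)OCC)C[C@H](O)[C@@H]2O1 | intermediate
14 | ethyl 3,4-O-isopropylidene-ent-quinate | O[C@H]1C[C@@](O)(C(=O)OCC)C[C@H](O2)[C@@H]1OC2(C)C | intermediate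
15 | allyl 3,4-O-isopropylidene-ent-quinate | O[C@H]1C[C@@](O)(C(=O)OCC=C)C[C@H](O2)[C@@H]1OC2(C)C | intermediate
16 | caffeic acid, (E)-3-(3,4-dihydroxyphenyl)prop-2-enoic acid | O=C(O)/C=C/c1ccc(O)c(O)c1 | starting material
17 | tert-butyldimethylsilyl (E)-3-[3,4-bis(tert-butyldimethylsilyloxy)phenyl]prop-2-enoate | CC(C)(C)[Si](C)(C)OC(=O)/C=C/c1ccc(O[Si](C)(C)C(C)(C)C)c(O[Si](C)(C)C(C)(C)C)c1 | intermediate (not isolated)
18 | (E)-3-[3,4-bis(tert-butyldimethylsilyloxy)phenyl]prop-2-enoic acid | O=C(O)/C=C/c1ccc(O[Si](C)(C)C(C)(C)C)c(O[Si](C)(C)C(C)(C)C)c1 | intermediate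
19 | allyl 5-O-[(E)-3,4-bis(tert-butyldimethylsilyloxy)cinnamoyl]-3,4-O-isopropylidene-ent-quinate | O=C(/C=C/c1ccc(O[Si](C)(C)C(C)(C)C)c(O[Si](C)(C)C(C)(C)C)c1)O[C@H]1C[C@@](O)(C(=O)OCC=C)C[C@H](O2)[C@@H]1OC2(C)C | intermediate
20 | 1-O-triethylsilyl ether of 19 | O=C(/C=C/c1ccc(O[Si](C)(C)C(C)(C)C)c(O[Si](C)(C)C(C)(C)C)c1)O[C@H]1C[C@@](O[Si](CC)(CC)CC)(C(=O)OCC=C)C[C@H](O2)[C@@H]1OC2(C)C | intermediate
21 | 5-O-[(E)-3,4-bis(tert-butyldimethylsilyloxy)cinnamoyl]-3,4-O-isopropylidene-1-O-(triethylsilyl)-ent-quinic acid | O=C(/C=C/c1ccc(O[Si](C)(C)C(C)(C)C)c(O[Si](C)(C)C(C)(C)C)c1)O[C@H]1C[C@@](O[Si](CC)(CC)CC)(C(=O)O)C[C@H](O2)[C@@H]1OC2(C)C | intermediate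
22 | acid chloride of 21 | O=C(/C=C/c1ccc(O[Si](C)(C)C(C)(C)C)c(O[Si](C)(C)C(C)(C)C)c1)O[C@H]1C[C@@](O[Si](CC)(CC)CC)(C(=O)Cl)C[C@H](O2)[C@@H]1OC2(C)C | intermediate (not isolated)
23 | lithium C1-alkoxide of 19 | [Li+].O=C(/C=C/c1ccc(O[Si](C)(C)C(C)(C)C)c(O[Si](C)(C)C(C)(C)C)c1)O[C@H]1C[C@@]([O-])(C(=O)OCC=C)C[C@H](O2)[C@@H]1OC2(C)C | intermediate (not isolated)
24 | fully protected dimer: allyl 1-O-{5-O-[(E)-3,4-bis(tert-butyldimethylsilyloxy)cinnamoyl]-3,4-O-isopropylidene-1-O-(triethylsilyl)-ent-quinoyl}-5-O-[(E)-3,4-bis(tert-butyldimethylsilyloxy)cinnamoyl]-3,4-O-isopropylidene-ent-quinate | O=C(/C=C/c1ccc(O[Si](C)(C)C(C)(C)C)c(O[Si](C)(C)C(C)(C)C)c1)O[C@H]1C[C@@](O[Si](CC)(CC)CC)(C(=O)O[C@@]3(C(=O)OCC=C)C[C@H](OC(=O)/C=C/c4ccc(O[Si](C)(C)C(C)(C)C)c(O[Si](C)(C)C(C)(C)C)c4)[C@@H](OC5(C)C)[C@@H](O5)C3)C[C@H](O2)[C@@H]1OC2(C)C | intermediate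
25 | protected dimer acid (24 with the ring B carboxyl free) | O=C(/C=C/c1ccc(O[Si](C)(C)C(C)(C)C)c(O[Si](C)(C)C(C)(C)C)c1)O[C@H]1C[C@@](O[Si](CC)(CC)CC)(C(=O)O[C@@]3(C(=O)O)C[C@H](OC(=O)/C=C/c4ccc(O[Si](C)(C)C(C)(C)C)c(O[Si](C)(C)C(C)(C)C)c4)[C@@H](OC5(C)C)[C@@H](O5)C3)C[C@H](O2)[C@@H]1OC2(C)C | intermediate
26 | CNP0107948.2, 1-O-(5-O-caffeoyl-ent-quinoyl)-5-O-caffeoyl-ent-quinic acid | O=C(/C=C/c1ccc(O)c(O)c1)O[C@H]1C[C@@](O)(C(=O)O[C@@]2(C(=O)O)C[C@H](OC(=O)/C=C/c3ccc(O)c(O)c3)[C@@H](O)[C@@H](O)C2)C[C@H](O)[C@@H]1O | target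

Total step count: 16. Longest linear sequence: 15 steps (steps 1–9 and 11–16, from 1 to 26); step 10 is a one-step side branch.

Steps most likely to fail

Step 6 (key aldol). Three processes may defeat it. Enolisation may occur at the CH2 of the α-keto ester, followed by expulsion of the dioxolane oxygen. An open transition state may compete and erode facial selectivity at C1. The product may enolise further, leading to dehydration across C1–C2 or epimerisation at C4 towards the cis-fused acetal. The fallback makes the enolate regiospecifically from a halide; it sets out from 8 and comes back to the route at 12. Kinetic silylation of the methyl ketone of 8 (LiN(i-Pr)2, Me3SiCl, THF, −78 °C; the dithiane ester has no α-hydrogen) would give the trimethylsilyl enol ether F1. N-Bromosuccinimide, first in THF at −78 °C and then in NaHCO3-buffered aqueous acetone, would brominate the enol ether and hydrolyse the dithiane, giving the bromomethyl diketo ester F2. Zinc dust in THF at 0 °C would then form the bromozinc enolate F3 at C7 only, and its intramolecular Reformatsky-type addition to the α-keto ester would give 12 after buffered work-up.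

Step 14 (inter-ring ester). Acyl transfer between two fully substituted centres may simply not occur, or the alkoxide may instead pick up a silyl group from an aryl silyl ether. The fallback forms the ester on a more accessible acceptor before the caffeoyl groups are present; it sets out from 15 and 14 and comes back at 24.
- Donor: 15 would be silylated at both hydroxyls (Et3SiOTf, 2,6-lutidine) to the bis-silyl allyl ester F4. Deallylation (Pd(PPh3)4, morpholine) would give the bis-silyl acid F5, and 1-chloro-N,N,2-trimethylprop-1-en-1-amine would convert it to the bis-silyl acid chloride F6.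
- Acceptor: 14 would be lactonised through O5 (TsOH, toluene, reflux with removal of ethanol) to the 1,5-lactone acetonide F7, whose tied-back C1 hydroxyl is far easier to acylate.
- Coupling and return: F6 and F7 (DMAP, Et3N, CH2Cl2) would give the acylated lactone F8. Allyl alcohol with K2CO3 would open the strained lactone to the ring B allyl ester F9. Pyridinium p-toluenesulfonate in MeOH at 0 °C would remove the secondary silyl ether only, giving the diol F10. Double Steglich esterification of the two secondary hydroxyls with 18 (EDC·HCl, DMAP) would return 24.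

Step 4 (methyl ketone). Chemoselectivity may be lost, with the Grignard reagent also adding to the ethyl ester, or the reaction may stall at partial conversion. The fallback installs the ketone before the second ester is present; it sets out from 3 and comes back at 8. Treating 3 with MeMgBr (2.5 equiv, THF, 0 °C) would give the hydroxy methyl ketone F11. Triflation (Tf2O, 2,6-lutidine, CH2Cl2, −78 °C) would give the keto triflate F12, which would be displaced at −78 °C by the sodium enolate 6 to give 8.

Further compounds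
F1 | step 6 | ethyl 2-{[(4S,5R)-2,2-dimethyl-5-[1-(trimethylsilyloxy)ethenyl]-1,3-dioxolan-4-yl]methyl}-1,3-dithiane-2-carboxylate | C=C(O[Si](C)(C)C)[C@@H]1OC(C)(C)O[C@H]1CC2(C(=O)OCC)SCCCS2
F2 | step 6 | ethyl 3-[(4S,5R)-5-(bromoacetyl)-2,2-dimethyl-1,3-dioxolan-4-yl]-2-oxopropanoate | BrCC(=O)[C@@H]1OC(C)(C)O[C@H]1CC(=O)C(=O)OCC
F3 | step 6 | bromozinc enolate of 9 at C7 | C=C(O[Zn]Br)[C@@H]1OC(C)(C)O[C@H]1CC(=O)C(=O)OCC
F4 | step 14 | allyl 3,4-O-isopropylidene-1,5-bis-O-(triethylsilyl)-ent-quinate | CC[Si](CC)(CC)O[C@H]1C[C@@](O[Si](CC)(CC)CC)(C(=O)OCC=C)C[C@H](O2)[C@@H]1OC2(C)C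
F5 | step 14 | 3,4-O-isopropylidene-1,5-bis-O-(triethylsilyl)-ent-quinic acid | CC[Si](CC)(CC)O[C@H]1C[C@@](O[Si](CC)(CC)CC)(C(=O)O)C[C@H](O2)[C@@H]1OC2(C)C
F6 | step 14 | acid chloride of F5 | CC[Si](CC)(CC)O[C@H]1C[C@@](O[Si](CC)(CC)CC)(C(=O)Cl)C[C@H](O2)[C@@H]1OC2(C)C
F7 | step 14 | 3,4-O-isopropylidene-ent-quinic acid 1,5-lactone | O=C3O[C@H]1C[C@]3(O)C[C@H](O2)[C@@H]1OC2(C)C
F8 | step 14 | 1-O-[3,4-O-isopropylidene-1,5-bis-O-(triethylsilyl)-ent-quinoyl]-3,4-O-isopropylidene-ent-quinic acid 1,5-lactone | CC[Si](CC)(CC)O[C@H]1C[C@@](O[Si](CC)(CC)CC)(C(=O)O[C@@]3(C(=O)O6)C[C@H]6[C@@H](OC7(C)C)[C@@H](O7)C3)C[C@H](O2)[C@@H]1OC2(C)C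
F9 | step 14 | allyl 1-O-[3,4-O-isopropylidene-1,5-bis-O-(triethylsilyl)-ent-quinoyl]-3,4-O-isopropylidene-ent-quinate | CC[Si](CC)(CC)O[C@H]1C[C@@](O[Si](CC)(CC)CC)(C(=O)O[C@@]3(C(=O)OCC=C)C[C@H](O)[C@@H](OC7(C)C)[C@@H](O7)C3)C[C@H](O2)[C@@H]1OC2(C)C
F10 | step 14 | allyl 1-O-[3,4-O-isopropylidene-1-O-(triethylsilyl)-ent-quinoyl]-3,4-O-isopropylidene-ent-quinate | O[C@H]1C[C@@](O[Si](CC)(CC)CC)(C(=O)O[C@@]3(C(=O)OCC=C)C[C@H](O)[C@@H](OC7(C)C)[C@@H](O7)C3)C[C@H](O2)[C@@H]1OC2(C)C
F11 | step 4 | 1-[(4R,5S)-5-(hydroxymethyl)-2,2-dimethyl-1,3-dioxolan-4-yl]ethan-1-one | CC(=O)[C@@H]1OC(C)(C)O[C@H]1CO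
F12 | step 4 | [(4S,5R)-5-acetyl-2,2-dimethyl-1,3-dioxolan-4-yl]methyl trifluoromethanesulfonate | CC(=O)[C@@H]1OC(C)(C)O[C@H]1COS(=O)(=O)C(F)(F)F
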